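**Strategy.** C4 (the carbonyl carbon) and C7 of the cyclohexenone ring are read as the two carbons of a ketene added across 1,2-dimethylcyclopentene: the [2+2] sets both methyl-bearing quaternary ring-fusion carbons (C3a, C7a) cis in one step. The C5=C6 unit with its two side chains is then sewn into the strained C4–C7 bond. The key step is a palladium-catalysed two-carbon ring expansion (oxidative addition, β-carbon elimination, C–C reductive elimination). It closes the six-membered ring and forms the tetrasubstituted enone in one operation from a spiro (Z)-β-iodoalkenyl cyclobutanol, whose enone regiochemistry is already set by alkynylation and alkoxide-directed allylmagnesiation–iodination. The quaternary C7a leaves the C7–palladium intermediate without β-hydrogen.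

Key step: step 12

Remarks on the chemistry:
- Ar stands for 2-[(tert-butyldimethylsilyl)oxy]-5-methoxy-3-methylphenyl. The core is numbered as a hexahydro-4H-inden-4-one (C3a, C4–C7, C7a) and the four-membered intermediates as bicyclo[3.2.0]heptanes.
- Assumption: the ketal diastereomer that contains the (1R,5R) ketone is identified by X-ray analysis before step 9.
- Racemic 13 and 14 are drawn as one enantiomer. The carbinol carbon C6 of 19, 21, 22 and 23 is an unassigned mixture of epimers; it becomes the carbonyl carbon in step 12.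

Step 1
Reactants: 1 4-methoxy-2-methylphenol; 2 1-bromo-3-methylbut-2-ene (prenyl bromide)
Product: 4 4-methoxy-2-methyl-6-(3-methylbut-2-en-1-yl)phenol, via sodium phenolate 3 (not isolated)
Conditions: NaH, toluene, 0 °C to rt
Reagents that add atoms: prenyl bromide 2 (CC(C)=CCBr)
Why: Ortho C-alkylation of a phenoxide: in toluene the sodium phenolate should react as a tight ion pair at carbon, and only one ortho position is free because the para position carries OMe.

Step 2
Reactants: 4 4-methoxy-2-methyl-6-(3-methylbut-2-en-1-yl)phenol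
Product: 5 tert-butyl[4-methoxy-2-methyl-6-(3-methylbut-2-en-1-yl)phenoxy]dimethylsilane
Conditions: TBSCl, imidazole, DMF, 40 °C
Reagents that add atoms: tert-butyldimethylsilyl chloride (CC(C)(C)[Si](C)(C)Cl)
Why: Silyl ether formation masks the acidic, oxidation-prone phenol for the SeO2, organometallic and palladium steps, and the two flanking substituents should make the aryl silyl ether robust.

Step 3
Reactants: 5 tert-butyl[4-methoxy-2-methyl-6-(3-methylbut-2-en-1-yl)phenoxy]dimethylsilane
Product: 6 (2E)-4-Ar-2-methylbut-2-en-1-ol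
Conditions: SeO2 (cat.), t-BuOOH, CH2Cl2, 0 °C to rt
Reagents that add atoms: tert-butyl hydroperoxide (CC(C)(C)OO)
Why: Riley allylic oxidation (ene reaction, then [2,3]-sigmatropic shift) should attack the more substituted alkene terminus at the methyl group trans to the chain, which sets the (E)-trisubstituted alkene of the side chain.

Step 4
Reactants: 6 (2E)-4-Ar-2-methylbut-2-en-1-ol
Product: 7 (2E)-4-Ar-1-bromo-2-methylbut-2-ene
Conditions: CBr4, PPh3, CH2Cl2, 0 °C
Reagents that add atoms: carbon tetrabromide (BrC(Br)(Br)Br)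
Why: The Appel reaction should convert the primary allylic alcohol into the bromide by SN2 displacement without allylic transposition, so the (E) geometry is kept.

Step 5
Reactants: 7 (2E)-4-Ar-1-bromo-2-methylbut-2-ene; 8 ethynylmagnesium bromide
Product: 9 (4E)-6-Ar-4-methylhex-4-en-1-yne
Conditions: CuCl (cat.), THF, 0 °C to rt
Reagents that add atoms: ethynylmagnesium bromide 8 (C#C[Mg]Br)
Why: Copper-catalysed allylic substitution by the alkynyl Grignard reagent should occur at the unhindered CH2 terminus (SN2) and give the skipped enyne with the alkene untouched.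

Step 6
Reactants: 10 1,2-dimethylcyclopentene; 11 trichloroacetyl chloride
Product: 13 rac-(1S,5R)-7,7-dichloro-1,5-dimethylbicyclo[3.2.0]heptan-6-one, via dichloroketene 12 (not isolated)
Conditions: Zn–Cu couple, POCl3, Et2O, reflux
Reagents that add atoms: trichloroacetyl chloride 11 (ClC(=O)C(Cl)(Cl)Cl)
Why: The thermal ketene–alkene [2+2] cycloaddition of dichloroketene is suprafacial on the tetrasubstituted alkene, so both quaternary centres should form cis (racemic; the alkene is symmetric, so there is no regiochemical issue).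

Step 7
Reactants: 13 rac-(1S,5R)-7,7-dichloro-1,5-dimethylbicyclo[3.2.0]heptan-6-one
Product: 14 rac-(1R,5R)-1,5-dimethylbicyclo[3.2.0]heptan-6-one
Conditions: Zn, AcOH, 60 °C
Reagents that add atoms: none
Why: Reductive dechlorination of the α,α-dichloroketone by zinc in acetic acid (via the zinc enolate) should leave the cyclobutanone and both quaternary centres unchanged.

Step 8
Reactants: 14 rac-(1R,5R)-1,5-dimethylbicyclo[3.2.0]heptan-6-one; 15 (1R,2R)-1,2-diphenylethane-1,2-diol
Product: 16 (1R,4'R,5R,5'R)-1,5-dimethyl-4',5'-diphenylspiro[bicyclo[3.2.0]heptane-6,2'-[1,3]dioxolane]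
Conditions: TsOH (cat.), toluene, Dean–Stark, reflux; separation of the two diastereomeric ketals by chromatography or crystallisation
Reagents that add atoms: (1R,2R)-1,2-diphenylethane-1,2-diol 15 (O[C@H](c1ccccc1)[C@H](O)c1ccccc1)
Why: Acid-catalysed ketalisation with a C2-symmetric diol creates no new stereocentre, so the racemate should give just two diastereomeric ketals, and their separation (resolution via diastereomers) secures the absolute configuration of both quaternary centres.

Step 9
Reactants: 16 (1R,4'R,5R,5'R)-1,5-dimethyl-4',5'-diphenylspiro[bicyclo[3.2.0]heptane-6,2'-[1,3]dioxolane]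
Product: 17 (1R,5R)-1,5-dimethylbicyclo[3.2.0]heptan-6-one
Conditions: 2 M HCl, THF, 40 °C
Reagents that add atoms: water (O)
Why: Acid-catalysed ketal hydrolysis should release the enantiopure cyclobutanone and the recoverable diol; the quaternary centres cannot epimerise.

Step 10
Reactants: 9 (4E)-6-Ar-4-methylhex-4-en-1-yne; 17 (1R,5R)-1,5-dimethylbicyclo[3.2.0]heptan-6-one
Product: 19 (1R,5R)-6-[(4E)-6-Ar-4-methylhex-4-en-1-yn-1-yl]-1,5-dimethylbicyclo[3.2.0]heptan-6-ol, via lithium acetylide 18 (not isolated)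
Conditions: n-BuLi, THF, −78 °C; then 17, −78 to 0 °C
Reagents that add atoms: none
Why: 1,2-Addition of a lithium acetylide to the strained, strongly electrophilic cyclobutanone; the carbinol centre formed is destroyed in step 12, so its configuration does not matter.

Step 11
Reactants: 19 (1R,5R)-6-[(4E)-6-Ar-4-methylhex-4-en-1-yn-1-yl]-1,5-dimethylbicyclo[3.2.0]heptan-6-ol; 20 2-methylallylmagnesium chloride
Product: 22 (1R,5R)-6-[(1Z,4E)-6-Ar-2-iodo-4-methyl-1-(2-methylprop-2-en-1-yl)hexa-1,4-dien-1-yl]-1,5-dimethylbicyclo[3.2.0]heptan-6-ol, via oxamagnesacycle 21 (not isolated)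
Conditions: 2-methylallylmagnesium chloride (excess), THF, 0 to 60 °C; then I2, −40 to 0 °C
Reagents that add atoms: 2-methylallylmagnesium chloride 20 (CC(=C)C[Mg]Cl); iodine (II)
Why: Alkoxide-directed anti-carbomagnesiation of a propargylic alcohol by an allylic Grignard reagent should deliver the allyl group to the alkyne carbon next to the carbinol and magnesium to the distal carbon in a five-membered chelate, and iodinolysis with retention then gives the (Z)-iodoalkene with iodine cis to the carbinol carbon.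

Step 12
Reactants: 22 (1R,5R)-6-[(1Z,4E)-6-Ar-2-iodo-4-methyl-1-(2-methylprop-2-en-1-yl)hexa-1,4-dien-1-yl]-1,5-dimethylbicyclo[3.2.0]heptan-6-ol
Product: 25 (3aR,7aR)-6-[(2E)-4-Ar-2-methylbut-2-en-1-yl]-3a,7a-dimethyl-5-(2-methylprop-2-en-1-yl)-1,2,3,3a,7,7a-hexahydro-4H-inden-4-one, via oxapalladacyclopentene 23 (not isolated), via palladacycloheptenone 24 (not isolated)
Conditions: Pd(OAc)2 (10 mol %), PPh3 (20 mol %), Cs2CO3, toluene, 90 °C
Reagents that add atoms: none
Why: Proposed new method: oxidative addition of zerovalent palladium into the C–I bond and exchange of iodide for the caesium alkoxide should give the spiro oxapalladacyclopentene 23, whose strained four-membered ring opens by β-carbon elimination of the cyclobutanol C6–C7 bond (bicycloheptane numbering) to the seven-membered palladacycle 24, and C(sp2)–C(sp3) reductive elimination (the CH2–Pd carbon has no β-hydrogen) then forms the C6–C7 bond of the indenone. The closest known reaction types are the palladium-catalysed arylation and alkenylation of tert-cyclobutanols through β-carbon elimination and the nickel-catalysed insertion of alkynes into cyclobutanones, which is thought to pass through the same kind of spiro oxametallacyclopentene. The six-membered ring is closed by reductive elimination from a seven-membered metallacycle, in effect a two-carbon ring expansion in which the cyclobutane CH2 moves from the carbinol carbon to the iodine-bearing alkene carbon. No stereocentre is created: the carbinol carbon becomes the carbonyl carbon and the two quaternary centres are not touched, so the cis ring fusion and the absolute configuration come unchanged from 17. The step needs site selectivity between the two ring bonds at the carbinol carbon and the correct enone regiochemistry. The first is secured by the quaternary C5, whose migration would put palladium on a tertiary carbon, and the second is already built into 22, where the allyl-bearing alkene carbon is bonded to the future carbonyl carbon and iodine sits cis to it on the carbon that carries the aryl side chain.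

Step 13
Reactants: 25 (3aR,7aR)-6-[(2E)-4-Ar-2-methylbut-2-en-1-yl]-3a,7a-dimethyl-5-(2-methylprop-2-en-1-yl)-1,2,3,3a,7,7a-hexahydro-4H-inden-4-one
Product: 27 (3aR,7aR)-6-[(2E)-4-Ar-2-methylbut-2-en-1-yl]-5-(2-hydroxy-2-methylpropyl)-3a,7a-dimethyl-1,2,3,3a,7,7a-hexahydro-4H-inden-4-one, via organomercurial 26 (not isolated)
Conditions: Hg(OAc)2, THF–H2O, 0 °C; then NaBH4, aq. NaOH, 0 °C
Reagents that add atoms: water (O)
Why: Markovnikov oxymercuration–demercuration should be much faster at the 1,1-disubstituted alkene than at the trisubstituted side-chain alkene or the electron-poor tetrasubstituted enone, and the carbinol carbon carries two methyl groups after demercuration, so no stereocentre arises.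

Step 14
Reactants: 27 (3aR,7aR)-6-[(2E)-4-Ar-2-methylbut-2-en-1-yl]-5-(2-hydroxy-2-methylpropyl)-3a,7a-dimethyl-1,2,3,3a,7,7a-hexahydro-4H-inden-4-one
Product: 28 (3aR,7aR)-5-(2-hydroxy-2-methylpropyl)-6-[(2E)-4-(2-hydroxy-5-methoxy-3-methylphenyl)-2-methylbut-2-en-1-yl]-3a,7a-dimethyl-1,2,3,3a,7,7a-hexahydro-4H-inden-4-one
Conditions: TBAF, THF, 0 °C
Reagents that add atoms: none
Why: Fluoride-induced cleavage of the aryl silyl ether (desilylation) should leave the enone, the alkenes and the tertiary alcohol untouched.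

**Compound list**

1 | 4-methoxy-2-methylphenol | COc1ccc(O)c(C)c1 | starting material
2 | 1-bromo-3-methylbut-2-ene (prenyl bromide) | CC(C)=CCBr | starting material
3 | sodium 4-methoxy-2-methylphenolate | COc1ccc([O-])c(C)c1.[Na+] | intermediate (not isolated)
4 | 4-methoxy-2-methyl-6-(3-methylbut-2-en-1-yl)phenol | COc1cc(C)c(O)c(CC=C(C)C)c1 | intermediate
5 | tert-butyl[4-methoxy-2-methyl-6-(3-methylbut-2-en-1-yl)phenoxy]dimethylsilane | COc1cc(C)c(O[Si](C)(C)C(C)(C)C)c(CC=C(C)C)c1 | intermediate
6 | (2E)-4-{2-[(tert-butyldimethylsilyl)oxy]-5-methoxy-3-methylphenyl}-2-methylbut-2-en-1-ol | COc1cc(C)c(O[Si](C)(C)C(C)(C)C)c(C/C=C(\C)CO)c1 | intermediate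
7 | {2-[(2E)-4-bromo-3-methylbut-2-en-1-yl]-4-methoxy-6-methylphenoxy}(tert-butyl)dimethylsilane | COc1cc(C)c(O[Si](C)(C)C(C)(C)C)c(C/C=C(\C)CBr)c1 | intermediate
8 | ethynylmagnesium bromide | C#C[Mg]Br | starting material
9 | tert-butyl{4-methoxy-2-methyl-6-[(2E)-3-methylhex-2-en-5-yn-1-yl]phenoxy}dimethylsilane | COc1cc(C)c(O[Si](C)(C)C(C)(C)C)c(C/C=C(\C)CC#C)c1 | intermediate
10 | 1,2-dimethylcyclopentene | CC1=C(C)CCC1 | starting material
11 | trichloroacetyl chloride | ClC(=O)C(Cl)(Cl)Cl | starting material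
12 | dichloroketene | ClC(Cl)=C=O | intermediate (not isolated)
13 | rac-(1S,5R)-7,7-dichloro-1,5-dimethylbicyclo[3.2.0]heptan-6-one (cis-fused racemate, one enantiomer drawn) | O=C1C(Cl)(Cl)[C@@]2(C)CCC[C@@]12C | intermediate
14 | rac-(1R,5R)-1,5-dimethylbicyclo[3.2.0]heptan-6-one (cis-fused racemate, one enantiomer drawn) | O=C1C[C@@]2(C)CCC[C@@]12C | intermediate
15 | (1R,2R)-1,2-diphenylethane-1,2-diol | O[C@H](c1ccccc1)[C@H](O)c1ccccc1 | starting material
16 | (1R,4'R,5R,5'R)-1,5-dimethyl-4',5'-diphenylspiro[bicyclo[3.2.0]heptane-6,2'-[1,3]dioxolane] | O1[C@H](c3ccccc3)[C@@H](c3ccccc3)OC14C[C@@]2(C)CCC[C@@]42C | intermediate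
17 | (1R,5R)-1,5-dimethylbicyclo[3.2.0]heptan-6-one | O=C1C[C@@]2(C)CCC[C@@]12C | intermediate
18 | lithium acetylide of 9, [(4E)-6-{2-[(tert-butyldimethylsilyl)oxy]-5-methoxy-3-methylphenyl}-4-methylhex-4-en-1-yn-1-yl]lithium | COc1cc(C)c(O[Si](C)(C)C(C)(C)C)c(C/C=C(\C)CC#C[Li])c1 | intermediate (not isolated)
19 | (1R,5R)-6-[(4E)-6-{2-[(tert-butyldimethylsilyl)oxy]-5-methoxy-3-methylphenyl}-4-methylhex-4-en-1-yn-1-yl]-1,5-dimethylbicyclo[3.2.0]heptan-6-ol (C6 epimers) | COc1cc(C)c(O[Si](C)(C)C(C)(C)C)c(C/C=C(\C)CC#CC2(O)C[C@@]3(C)CCC[C@@]23C)c1 | intermediate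
20 | 2-methylallylmagnesium chloride | CC(=C)C[Mg]Cl | starting material
21 | spiro 2,5-dihydro-1,2-oxamagnesole chelate: magnesium bridges the C6 oxygen and the distal alkene carbon, and the proximal alkene carbon carries the 2-methylallyl group | COc1cc(C)c(O[Si](C)(C)C(C)(C)C)c(C/C=C(\C)CC2=C(CC(C)=C)C3(O[Mg]2)C[C@@]4(C)CCC[C@@]34C)c1 | intermediate (not isolated)
22 | (1R,5R)-6-[(1Z,4E)-6-{2-[(tert-butyldimethylsilyl)oxy]-5-methoxy-3-methylphenyl}-2-iodo-4-methyl-1-(2-methylprop-2-en-1-yl)hexa-1,4-dien-1-yl]-1,5-dimethylbicyclo[3.2.0]heptan-6-ol (C6 epimers) | COc1cc(C)c(O[Si](C)(C)C(C)(C)C)c(C/C=C(\C)C/C(I)=C(\CC(C)=C)C2(O)C[C@@]3(C)CCC[C@@]23C)c1 | intermediate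
23 | spiro oxapalladacyclopentene: palladium bridges the C6 oxygen and the former iodine-bearing carbon (phosphine ligands omitted) | COc1cc(C)c(O[Si](C)(C)C(C)(C)C)c(C/C=C(\C)CC2=C(CC(C)=C)C3(O[Pd]2)C[C@@]4(C)CCC[C@@]34C)c1 | intermediate (not isolated)
24 | seven-membered palladacycloheptenone: palladium bridges the alkenyl carbon and the former cyclobutane CH2 (phosphine ligands omitted) | COc1cc(C)c(O[Si](C)(C)C(C)(C)C)c(C/C=C(\C)CC2=C(CC(C)=C)C(=O)[C@]3(C)CCC[C@]3(C)C[Pd]2)c1 | intermediate (not isolated)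
25 | (3aR,7aR)-6-[(2E)-4-{2-[(tert-butyldimethylsilyl)oxy]-5-methoxy-3-methylphenyl}-2-methylbut-2-en-1-yl]-3a,7a-dimethyl-5-(2-methylprop-2-en-1-yl)-1,2,3,3a,7,7a-hexahydro-4H-inden-4-one | COc1cc(C)c(O[Si](C)(C)C(C)(C)C)c(C/C=C(\C)CC2=C(CC(C)=C)C(=O)[C@]3(C)CCC[C@]3(C)C2)c1 | intermediate
26 | β-hydroxyalkylmercury acetate from 25 (AcOHg–CH2–C(CH3)(OH)–CH2– at C5; carbinol carbon unassigned) | COc1cc(C)c(O[Si](C)(C)C(C)(C)C)c(C/C=C(\C)CC2=C(CC(C)(O)C[Hg]OC(C)=O)C(=O)[C@]3(C)CCC[C@]3(C)C2)c1 | intermediate (not isolated)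
27 | (3aR,7aR)-6-[(2E)-4-{2-[(tert-butyldimethylsilyl)oxy]-5-methoxy-3-methylphenyl}-2-methylbut-2-en-1-yl]-5-(2-hydroxy-2-methylpropyl)-3a,7a-dimethyl-1,2,3,3a,7,7a-hexahydro-4H-inden-4-one | COc1cc(C)c(O[Si](C)(C)C(C)(C)C)c(C/C=C(\C)CC2=C(CC(C)(C)O)C(=O)[C@]3(C)CCC[C@]3(C)C2)c1 | intermediate
28 | (3aR,7aR)-5-(2-hydroxy-2-methylpropyl)-6-[(2E)-4-(2-hydroxy-5-methoxy-3-methylphenyl)-2-methylbut-2-en-1-yl]-3a,7a-dimethyl-1,2,3,3a,7,7a-hexahydro-4H-inden-4-one | COc1cc(C)c(O)c(C/C=C(\C)CC2=C(CC(C)(C)O)C(=O)[C@]3(C)CCC[C@]3(C)C2)c1 | target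

**Step count and risks**

Total step count: 14. Longest linear sequence: 10 steps (steps 1–5, then 10–14); the core branch (steps 6–9) joins at step 10.

Steps most likely to fail:

Step 12 (proposed new method). The palladium alkoxide is held in a five-membered chelate and may not reach the geometry needed for β-carbon elimination, so that protodeiodination or decomposition of the alkenylpalladium species takes over. The fallback uses the known insertion of an internal alkyne into a cyclobutanone under zerovalent nickel catalysis and sets out from bromide 7 and ketone 17. Coupling of 7 with commercial 2-methylpent-4-yn-2-ol (CuI, K2CO3, NaI, DMF) should give (7E)-9-Ar-2,7-dimethylnon-7-en-4-yn-2-ol F1. Ni(cod)2 and PCy3 in toluene at 100 °C should then insert F1 into the C6–C7 bond of 17 and give 27 directly. This variant has no control over the orientation of the alkyne, so the regioisomeric enone (3aR,7aR)-5-[(2E)-4-Ar-2-methylbut-2-en-1-yl]-6-(2-hydroxy-2-methylpropyl)-3a,7a-dimethyl-1,2,3,3a,7,7a-hexahydro-4H-inden-4-one F2 is expected as well and has to be removed by chromatography. The fallback comes back to the route at 27.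

Step 11. Carbomagnesiation of the internal alkyne next to a hindered tertiary alkoxide may be slow, and the excess Grignard reagent may deprotonate the doubly activated CH2 between alkyne and alkene, leading to alkyne–allene isomerisation. The fallback introduces the C5 substituent after ring formation and sets out from 19. Hydroxyl-directed trans-hydroalumination with NaAlH2(OCH2CH2OMe)2 followed by I2 should give (1R,5R)-6-[(1Z,4E)-6-Ar-2-iodo-4-methylhexa-1,4-dien-1-yl]-1,5-dimethylbicyclo[3.2.0]heptan-6-ol F3. Ring expansion under the conditions of step 12 should give (3aR,7aR)-6-[(2E)-4-Ar-2-methylbut-2-en-1-yl]-3a,7a-dimethyl-1,2,3,3a,7,7a-hexahydro-4H-inden-4-one F4. α-Iodination of the enone (I2, pyridine, CH2Cl2) should give the 5-iodo derivative (3aR,7aR)-6-[(2E)-4-Ar-2-methylbut-2-en-1-yl]-5-iodo-3a,7a-dimethyl-1,2,3,3a,7,7a-hexahydro-4H-inden-4-one F5. Stille coupling of F5 with tributyl(2-methylallyl)stannane (Pd2(dba)3, AsPh3, CuI, DMF) comes back to the route at 25. This fallback still relies on the ring expansion of step 12; if that also fails, the fallback for step 12 applies.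

Step 13. Mercuration may not discriminate well enough between the 1,1-disubstituted alkene and the trisubstituted side-chain alkene, and the enone may be reduced during demercuration. The fallback builds the tertiary alcohol from a terminal alkene and sets out from 19. Allylmagnesium bromide followed by I2 (as in step 11) should give (1R,5R)-6-[(1Z,4E)-6-Ar-2-iodo-4-methyl-1-(prop-2-en-1-yl)hexa-1,4-dien-1-yl]-1,5-dimethylbicyclo[3.2.0]heptan-6-ol F6. Ring expansion as in step 12 should give (3aR,7aR)-6-[(2E)-4-Ar-2-methylbut-2-en-1-yl]-3a,7a-dimethyl-5-(prop-2-en-1-yl)-1,2,3,3a,7,7a-hexahydro-4H-inden-4-one F7. Tsuji–Wacker oxidation of the monosubstituted alkene (PdCl2, CuCl, O2, DMF–H2O) should give the methyl ketone (3aR,7aR)-6-[(2E)-4-Ar-2-methylbut-2-en-1-yl]-3a,7a-dimethyl-5-(2-oxopropyl)-1,2,3,3a,7,7a-hexahydro-4H-inden-4-one F8. Chemoselective methyl addition to the unhindered ketone with MeTi(OiPr)3 (Et2O, 0 °C to rt) comes back to the route at 27.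

**Further compounds**

F1 | step 12 | (7E)-9-{2-[(tert-butyldimethylsilyl)oxy]-5-methoxy-3-methylphenyl}-2,7-dimethylnon-7-en-4-yn-2-ol | COc1cc(C)c(O[Si](C)(C)C(C)(C)C)c(C/C=C(\C)CC#CCC(C)(C)O)c1
F2 | step 12 | (3aR,7aR)-5-[(2E)-4-{2-[(tert-butyldimethylsilyl)oxy]-5-methoxy-3-methylphenyl}-2-methylbut-2-en-1-yl]-6-(2-hydroxy-2-methylpropyl)-3a,7a-dimethyl-1,2,3,3a,7,7a-hexahydro-4H-inden-4-one | COc1cc(C)c(O[Si](C)(C)C(C)(C)C)c(C/C=C(\C)CC2=C(CC(C)(C)O)C[C@@]3(C)CCC[C@@]3(C)C2=O)c1
F3 | step 11 | (1R,5R)-6-[(1Z,4E)-6-{2-[(tert-butyldimethylsilyl)oxy]-5-methoxy-3-methylphenyl}-2-iodo-4-methylhexa-1,4-dien-1-yl]-1,5-dimethylbicyclo[3.2.0]heptan-6-ol | COc1cc(C)c(O[Si](C)(C)C(C)(C)C)c(C/C=C(\C)C/C(I)=C/C2(O)C[C@@]3(C)CCC[C@@]23C)c1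
F4 | step 11 | (3aR,7aR)-6-[(2E)-4-{2-[(tert-butyldimethylsilyl)oxy]-5-methoxy-3-methylphenyl}-2-methylbut-2-en-1-yl]-3a,7a-dimethyl-1,2,3,3a,7,7a-hexahydro-4H-inden-4-one | COc1cc(C)c(O[Si](C)(C)C(C)(C)C)c(C/C=C(\C)CC2=CC(=O)[C@]3(C)CCC[C@]3(C)C2)c1
F5 | step 11 | (3aR,7aR)-6-[(2E)-4-{2-[(tert-butyldimethylsilyl)oxy]-5-methoxy-3-methylphenyl}-2-methylbut-2-en-1-yl]-5-iodo-3a,7a-dimethyl-1,2,3,3a,7,7a-hexahydro-4H-inden-4-one | COc1cc(C)c(O[Si](C)(C)C(C)(C)C)c(C/C=C(\C)CC2=C(I)C(=O)[C@]3(C)CCC[C@]3(C)C2)c1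
F6 | step 13 | (1R,5R)-6-[(1Z,4E)-6-{2-[(tert-butyldimethylsilyl)oxy]-5-methoxy-3-methylphenyl}-2-iodo-4-methyl-1-(prop-2-en-1-yl)hexa-1,4-dien-1-yl]-1,5-dimethylbicyclo[3.2.0]heptan-6-ol | COc1cc(C)c(O[Si](C)(C)C(C)(C)C)c(C/C=C(\C)C/C(I)=C(\CC=C)C2(O)C[C@@]3(C)CCC[C@@]23C)c1
F7 | step 13 | (3aR,7aR)-6-[(2E)-4-{2-[(tert-butyldimethylsilyl)oxy]-5-methoxy-3-methylphenyl}-2-methylbut-2-en-1-yl]-3a,7a-dimethyl-5-(prop-2-en-1-yl)-1,2,3,3a,7,7a-hexahydro-4H-inden-4-one | COc1cc(C)c(O[Si](C)(C)C(C)(C)C)c(C/C=C(\C)CC2=C(CC=C)C(=O)[C@]3(C)CCC[C@]3(C)C2)c1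
F8 | step 13 | (3aR,7aR)-6-[(2E)-4-{2-[(tert-butyldimethylsilyl)oxy]-5-methoxy-3-methylphenyl}-2-methylbut-2-en-1-yl]-3a,7a-dimethyl-5-(2-oxopropyl)-1,2,3,3a,7,7a-hexahydro-4H-inden-4-one | COc1cc(C)c(O[Si](C)(C)C(C)(C)C)c(C/C=C(\C)CC2=C(CC(C)=O)C(=O)[C@]3(C)CCC[C@]3(C)C2)c1
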